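## Structural features

The target is a 2-arylchromen-4-one. A benzene ring (ring A) is fused through C4a–C8a to a 4-pyranone (ring C: O1, C2, C3, C4, C4a, C8a), and a second benzene ring (ring B) is attached to C2 by the single bond C2–C1'. The molecule is flat and has no stereocentre, so no stereocentres stand next to each other and the whole difficulty is positional. Each benzene ring carries three contiguous oxygens, exactly one of which is a free hydroxyl: C7–OH beside the methoxy groups on C6 and C5, and C5'–OH beside those on C4' and C3'. Ring A carries a fourth oxygen, O1 on C8a, and C8 is its only C–H. The real problem is to obtain this fully differentiated ring A without positional isomers and to keep one hydroxyl on each ring distinguishable to the end. The fragile points are three: the C5 methoxy group peri to the C4 carbonyl (removed by BBr3, BCl3 or AlCl3), the C2=C3 enone bond (reducible, and opened by hot hydroxide), and the free phenols (easily oxidised). The key step uses the fact that C4a has only two ortho neighbours, C5 with its methoxy group and C8a. If C8a enters as C–H it lies para to the C6 methoxy group and within reach of the oxygen on C2 of an open 1,3-diketone, so O1–C8a can be the last skeletal bond formed and ring A can come from a 2,3,4-trioxygenated acetophenone.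

## Logic of the disconnections

**10 back to 8 (through 9).** Only the O7–CH2Ph ether bond and the O5'–C(=O)tBu ester bond are cut. Free phenols cannot pass through an oxidation, and the two caps are deliberately unlike: an ether on O7 keeps ring A electron-rich, while an acyl group on O5' makes ring B poorer in electrons and crowds C6'. The skeleton is not simplified; the gain is that the selectivity of the oxidation is written into the protecting groups. The forward demand is removal of both caps without touching the C5 methoxy group, the enone or ring C, which mild methanolysis followed by hydrogenolysis at atmospheric pressure should meet in one pot. A benzyl carbonate on O5' would allow a single hydrogenolysis, but it is less inert to the amide base used earlier and was set aside for safety.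

**8 back to 7.** The O1–C8a bond is cut, which opens ring C. This is the only disconnection that lets ring A enter without an oxygen at C8a, so no 2-hydroxy-4,5,6-trioxygenated acetophenone is needed. The heterocycle becomes an acyclic diaryl 1,3-diketone and the tetraoxygenated ring A becomes a trioxygenated one. The forward demand is heavy: an oxidative C–H oxygenation that selects C8a–H over C2'–H and C6'–H of ring B and over ipso attack at C5, and that stops after two electrons.

**7 back to 3 and 6.** The C3–C2 bond is cut, between the central methylene carbon and the carbonyl carbon beside ring B. This is the polarity of a crossed Claisen condensation and it divides the molecule into two monoaryl halves of similar size, each carrying one protected hydroxyl. The forward step must give C-acylation and not O-acylation, must not double-acylate, and must leave the aryl ester alone.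

**6 back to 5 and 4.** The C(=O)–Cl bond and then the pivalate O–C(=O) bond are cut. The acid chloride is the activated form needed for the enolate, and the pivalate is put on while the carboxyl group is still a carboxylate. The forward steps must acylate the phenol and not the carboxylate, and must activate the acid without harming the ester.

**3 back to 2 and 1.** The two O–CH3 bonds on the future O5 and O6 are cut, then the O7–CH2Ph bond. All three oxygens and the acetyl group are already correctly placed in 1, so only their differentiation remains. The forward demand is one selective monoalkylation, which rests on the 4-hydroxyl being the most acidic and the only one not hydrogen-bonded or flanked on both sides.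

## Other disconnections considered

**Alternative 1:** The cut runs through C1'–C2 and C2–C3, so C2 is supplied by carbon monoxide A4. In the forward key step zerovalent palladium would insert into the C–Br bond of 5-bromo-1,2-dimethoxy-3-(methoxymethoxy)benzene A3, take up A4, and transfer the aroyl group to the enolate of 1-[6-hydroxy-2,3-dimethoxy-4-(methoxymethoxy)phenyl]ethanone A2. The product would be the 2-hydroxyaryl diketone A1, and acid would then close ring C and remove both acetal caps.
- In its favour: carbonylative α-arylation of ketones is an established reaction class. O1 is already on C8a, so the ring closure has no site-selectivity question. On mechanism this alternative is better than the chosen plan. Its one-pot acid endgame is the equal of the chosen one-pot endgame.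
- Against it: the difficulty moves into A2. The phenol from which A2 would be made by acylation has two different free ortho positions, so the ring A pattern is not secured without a longer route. The free ortho-phenol of A2 can also be O-aroylated by the acylpalladium species. A3 needs its own preparation, and A4 must be handled under pressure or from a surrogate.
- Comparison: on structure the chosen plan is stronger, since 3 comes from 1 in two steps with the oxygens already placed. On step economy the alternative is likely longer by the steps spent on A2 and A3.

**Alternative 2:** Ring A is removed altogether and is built by forming C8–C8a. Heating the racemic cyclobutenone A6 would bring about a four-electron ring opening followed by a six-electron closure, in which the former carbonyl carbon (C8a) bonds to the vinyl terminus (C8). Tautomerisation would give phenol A5, with the masked acetyl group on C4a.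
- In its favour: every ring A oxygen is placed by the order in which dimethyl squarate A7 is elaborated, and the C7 oxygen arrives already differentiated as a tert-butyl ether. No selective alkylation of a triol is needed. On positional certainty it equals the chosen plan, and on mechanistic reliability (pericyclic steps, no oxidant) it is better.
- Against it: it constructs a benzene ring that can be bought with the right oxygens. It needs two cryogenic organolithium additions, a rearrangement and an O-methylation before the thermolysis. After it come dithiane removal, aroylation, cyclodehydration and deprotection. Dithiane removal uses oxidants or heavy-metal salts in the presence of an electron-rich phenol, and the tert-butyl ether limits the acid that can be used later.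
- Comparison: roughly twice the number of steps of the chosen plan, for a gain only in the certainty of one bond-forming step.

**Alternative 3:** The cuts are C4a–C4, C4–C3 and O1–C2, so C4 comes from carbon monoxide A4. Zerovalent palladium would insert into the C–I bond of iodophenol A9, take up A4 and couple with the terminal alkyne A10 (carbonylative Sonogashira coupling). The phenol oxygen would then add to the triple bond in the 6-endo sense to give the bis-silyl flavone A8, and fluoride would remove both silyl groups.
- In its favour: it is the most convergent of the four plans, forming two C–C bonds and the C–O bond in one operation. The reaction class is known, and one reagent removes both caps. On convergency and precedent it is better than the chosen plan; in the endgame it is equal.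
- Against it: A9 must carry iodine between the hydroxyl and a methoxy group on a phenol that has a second free ortho position. The ring A pattern therefore rests on an iodination whose selectivity is open. The doubly ortho-substituted C–I bond is hindered toward insertion, 5-exo closure to an aurone competes with flavone formation, and A10 needs a one-carbon homologation of an aldehyde.
- Comparison: on structure the chosen plan is safer, because its ring A oxygens come from 1. On mechanism Alternative 3 is safer. Step counts should be similar.

Key step: step 6

Remarks on the chemistry:
- Flavone numbering (O1, C2, C3, C4, C4a, C5–C8, C8a; ring B C1'–C6') is used for all intermediates, including those made before ring C exists.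
- An atom-by-atom check of the open diketone against the closed flavone shows the benzoyl oxygens on C2, C3, C4 becoming those on C5, C6, C7, and the free benzoyl C6–H becoming C8a. Both structures are consistent with the target and no structural correction is needed.
- The ether/ester pair of caps is kept. The improvements lie in how the precursor is used (neutral enol, no added base, high dilution) and in running the two deprotections in one pot.
- Both starting materials are assumed to be purchasable.

## Route

Step 1
Reactants: 1 2,3,4-trihydroxyacetophenone (gallacetophenone)
Product: 2 1-(4-benzyloxy-2,3-dihydroxyphenyl)ethanone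
Conditions: BnBr (1.05 equiv), NaHCO3 (1.5 equiv), DMF, N2, 40 °C
Reagents that add atoms: benzyl bromide, BrCc1ccccc1
Why: Regioselective Williamson etherification; the 4-OH is para to the acetyl group (a vinylogous acid) and is the only hydroxyl ionised by hydrogencarbonate, whereas the 2-OH is held in a hydrogen bond to the carbonyl and the 3-OH is the least acidic, so one equivalent of benzyl bromide should alkylate O4. Exclusion of air protects the pyrogallol unit.

Step 2
Reactants: 2 1-(4-benzyloxy-2,3-dihydroxyphenyl)ethanone
Product: 3 1-(4-benzyloxy-2,3-dimethoxyphenyl)ethanone
Conditions: MeI (5 equiv), K2CO3 (4 equiv), DMF, N2, 50 °C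
Reagents that add atoms: iodomethane, CI
Why: Exhaustive Williamson O-methylation; the chelated 2-OH reacts last and needs the excess of MeI and the warming. K2CO3 is too weak to enolise the methyl ketone appreciably, so C-methylation is not expected.

Step 3
Reactants: 4 3-hydroxy-4,5-dimethoxybenzoic acid
Product: 5 3,4-dimethoxy-5-(pivaloyloxy)benzoic acid
Conditions: PivCl (1.3 equiv), NaOH (2.2 equiv), H2O/THF, 0 °C; then aq. HCl
Reagents that add atoms: pivaloyl chloride, CC(C)(C)C(=O)Cl
Why: Schotten–Baumann acylation; in aqueous base the phenoxide is the reactive nucleophile and any mixed anhydride formed at the carboxylate is hydrolysed back. Acidification returns the free acid with the hindered pivalate in place.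

Step 4
Reactants: 5 3,4-dimethoxy-5-(pivaloyloxy)benzoic acid
Product: 6 3,4-dimethoxy-5-(pivaloyloxy)benzoyl chloride
Conditions: (COCl)2 (1.5 equiv), DMF (cat.), CH2Cl2, 0 °C → rt; evaporate
Reagents that add atoms: oxalyl chloride, O=C(Cl)C(=O)Cl
Why: Standard conversion of an acid into its chloride through the Vilsmeier-type chloroiminium catalyst; the aryl pivalate and the methyl ethers are inert to anhydrous HCl. The crude chloride is used directly after removal of volatiles.

Step 5
Reactants: 3 1-(4-benzyloxy-2,3-dimethoxyphenyl)ethanone; 6 3,4-dimethoxy-5-(pivaloyloxy)benzoyl chloride
Product: 7 1-(4-benzyloxy-2,3-dimethoxyphenyl)-3-[3,4-dimethoxy-5-(pivaloyloxy)phenyl]propane-1,3-dione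
Conditions: 3, LiN(SiMe3)2 (2.2 equiv), THF, −78 °C; then 6 (1.0 equiv), −78 → 0 °C; aq. NH4Cl
Reagents that add atoms: none
Why: Crossed Claisen-type C-acylation of a lithium enolate by an acid chloride; 3 has a single enolisable position, and the second equivalent of amide deprotonates 7 as it forms, which keeps the enolate of 3 from being used up as a base and blocks a second acylation. The tert-butyl group keeps the aryl pivalate inert at low temperature.

Step 6
Reactants: 7 1-(4-benzyloxy-2,3-dimethoxyphenyl)-3-[3,4-dimethoxy-5-(pivaloyloxy)phenyl]propane-1,3-dione
Product: 8 5-(7-benzyloxy-5,6-dimethoxy-4-oxo-4H-chromen-2-yl)-2,3-dimethoxyphenyl pivalate (the 7-O-benzyl-5'-O-pivaloyl flavone)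
Conditions: graphite anode, Pt cathode, undivided cell, constant current (5 mA cm−2, 2.2 F mol−1), Bu4NPF6 (0.1 M), (CF3)2CHOH/CH2Cl2 (4:1), 0.01 M, rt
Reagents that add atoms: none
Why: Proposed new method: diketone 7 exists as its chelated enol, and removal of one electron at the graphite anode from the ring A/enol π-system in (CF3)2CHOH (a solvent that stabilises radical cations and is itself hard to oxidise) places positive charge on C8a, the ring A carbon para to the C6 methoxy group, where the enol oxygen on C2 can add through a six-membered transition state; a second electron transfer and loss of the C8a proton rearomatise ring A and make the closure irreversible, while the protons are reduced to H2 at the cathode; the closest known reaction types are anodic dehydrogenative C–O cyclisations of 2-arylbenzoic acids to benzocoumarins and of N-aryl amides to benzoxazoles and the oxidative closure of α-aryl ketones to benzofurans, none of which forms a pyranone ring from an enol oxygen. If the alkoxide formed at the cathode deprotonates 7 and the enolate is oxidised first, the resulting oxygen-delocalised radical is electrophilic and should attack the same electron-rich carbon, so both pathways converge on O1–C8a. Ring C closes as a six-membered ring by attack of oxygen on an sp2 carbon, with the fusion bond C4a–C8a inside the new ring and the attacked C8a=C8 π-bond outside it (6-exo-trig in that sense). No stereocentre is formed. The step needs site selectivity for C8a–H over C2'–H and C6'–H of ring B and over ipso attack at C5: ring A carries three ether donors and is twisted out of conjugation with the C4 carbonyl by the C5 methoxy group, whereas ring B is coplanar with its carbonyl, carries the poorly donating pivalate, and has its better activated C6'–H (para to the C3' methoxy group) shielded by the tert-butyl group. Ipso attack at C5 would give a ketal-type radical that cannot lose a proton and can only revert. High dilution and a charge only a little above 2 F mol−1 are chosen to suppress intermolecular coupling at C8 or C3 and over-oxidation of 8, which no longer has an oxidisable enol.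

Step 7
Reactants: 8 5-(7-benzyloxy-5,6-dimethoxy-4-oxo-4H-chromen-2-yl)-2,3-dimethoxyphenyl pivalate
Product: 10 7,5'-dihydroxy-5,6,3',4'-tetramethoxyflavone (the target), via 7-O-benzyl-5'-hydroxyflavone 9 (not isolated)
Conditions: K2CO3 (2 equiv), MeOH/THF, rt; AcOH (4 equiv); then H2 (1 atm), 10% Pd/C, rt
Reagents that add atoms: none
Why: Base-catalysed transesterification frees the C5' phenol, since aryl esters are activated toward methanolysis and the flavone is stable to K2CO3 at room temperature. After neutralisation, hydrogenolysis of the O–benzyl bond on Pd/C frees the C7 phenol. The methyl ethers are untouched, and at 1 atm the conjugated C2=C3 bond of a flavone should be reduced much more slowly than a benzyl ether is cleaved.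

## Compound list

1 | 2,3,4-trihydroxyacetophenone (gallacetophenone) | CC(=O)c1ccc(O)c(O)c1O | starting material
2 | 1-(4-benzyloxy-2,3-dihydroxyphenyl)ethanone | CC(=O)c1ccc(OCc2ccccc2)c(O)c1O | intermediate
3 | 1-(4-benzyloxy-2,3-dimethoxyphenyl)ethanone | CC(=O)c1ccc(OCc2ccccc2)c(OC)c1OC | intermediate
4 | 3-hydroxy-4,5-dimethoxybenzoic acid | COc1cc(C(=O)O)cc(O)c1OC | starting material
5 | 3,4-dimethoxy-5-(pivaloyloxy)benzoic acid | COc1cc(C(=O)O)cc(OC(=O)C(C)(C)C)c1OC | intermediate
6 | 3,4-dimethoxy-5-(pivaloyloxy)benzoyl chloride | COc1cc(C(=O)Cl)cc(OC(=O)C(C)(C)C)c1OC | intermediate
7 | 1-(4-benzyloxy-2,3-dimethoxyphenyl)-3-[3,4-dimethoxy-5-(pivaloyloxy)phenyl]propane-1,3-dione | COc1c(OC)c(OCc2ccccc2)ccc1C(=O)CC(=O)c1cc(OC)c(OC)c(OC(=O)C(C)(C)C)c1 | intermediate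
8 | 5-(7-benzyloxy-5,6-dimethoxy-4-oxo-4H-chromen-2-yl)-2,3-dimethoxyphenyl pivalate | COc1cc(-c2cc(=O)c3c(OC)c(OC)c(OCc4ccccc4)cc3o2)cc(OC(=O)C(C)(C)C)c1OC | intermediate
9 | 7-benzyloxy-2-(3-hydroxy-4,5-dimethoxyphenyl)-5,6-dimethoxy-4H-chromen-4-one | COc1cc(-c2cc(=O)c3c(OC)c(OC)c(OCc4ccccc4)cc3o2)cc(O)c1OC | intermediate (not isolated)
10 | 7-hydroxy-2-(3-hydroxy-4,5-dimethoxyphenyl)-5,6-dimethoxy-4H-chromen-4-one (7,5'-dihydroxy-5,6,3',4'-tetramethoxyflavone) | COc1cc(-c2cc(=O)c3c(OC)c(OC)c(O)cc3o2)cc(O)c1OC | target

## Step count and least certain steps

Total step count: 7 (two in the ring A branch, two in the ring B branch, the coupling, the key step, and the one-pot double deprotection).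
Longest linear sequence: 5 steps (steps 1, 2, 5, 6, 7; the branch through steps 3, 4, 5, 6, 7 is equally long).

**Step 6 (key step, the proposed new method).**
- What may go wrong: closure at the wrong site (an ortho C–H of ring B, or ipso at C5 with loss of the methoxy group), intermolecular dehydrodimerisation through C8 or C3, or solvent capture at C3. The two rings differ only modestly in oxidation potential, and oxidised 1,3-dicarbonyl species are prone to coupling.
- Fallback (known chemistry, O1 installed before ring closure): it sets out from 3 and returns at 8.
  - The ketone of 3 directs an ortho C–H hydroxylation at its only free ortho position, using catalytic Pd(OAc)2 (divalent palladium) and PhI(OCOCF3)2 in 1,2-dichloroethane at 80 °C. This should give 1-(4-benzyloxy-6-hydroxy-2,3-dimethoxyphenyl)ethanone F1.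
  - The dianion of F1 (LiN(SiMe3)2, 3.2 equiv, THF, −78 °C) is C-aroylated with 6 to give 1-(4-benzyloxy-6-hydroxy-2,3-dimethoxyphenyl)-3-[3,4-dimethoxy-5-(pivaloyloxy)phenyl]propane-1,3-dione F2. This is the direct variant of the Baker–Venkataraman construction.
  - Acid-catalysed cyclodehydration (TsOH, toluene, 80 °C) closes ring C from the C8a phenol onto the C2 carbonyl and gives 8.

**Step 5.**
- What may go wrong: O-acylation of the enolate, incomplete conversion through proton transfer from product to enolate, or attack of the amide base on the aryl ester. An acid chloride is an unselective electrophile, and the product is far more acidic than the starting ketone.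
- Fallback (aldol addition then oxidation in place of acylation): it sets out from 6 and 3 and returns at 7.
  - 6 is reduced with LiAlH(OtBu)3 in THF at −78 °C to 5-formyl-2,3-dimethoxyphenyl pivalate F3.
  - The lithium enolate of 3 (LiN(iPr)2, THF, −78 °C) adds to F3 to give the racemic aldol 1-(4-benzyloxy-2,3-dimethoxyphenyl)-3-[3,4-dimethoxy-5-(pivaloyloxy)phenyl]-3-hydroxypropan-1-one F4.
  - Oxidation of the secondary alcohol with Dess–Martin periodinane in CH2Cl2 gives 7; the stereocentre of F4 disappears in this oxidation.

**Step 1.**
- What may go wrong: loss of site selectivity (alkylation at O3 or double alkylation) and air oxidation of the pyrogallol unit under base. The acidity gap between the 4-OH and the 3-OH is the only control element.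
- Fallback (temporary masking of the competing diol): it sets out from 1 and returns at 2.
  - Aqueous Na2B4O7·10H2O with NaOH converts 1 into the cyclic 2,3-borate of gallacetophenone F5, which leaves only the 4-phenoxide free.
  - Alkylation with benzyl bromide in water/acetone at 50 °C gives the 4-O-benzyl borate F6.
  - Acidification releases boric acid and 2.

**Step 7.**
- What may go wrong: over-reduction of the C2=C3 bond during hydrogenolysis, or stalling of the debenzylation when the catalyst is poisoned by the salts of the first stage.
- Fallback (non-reductive cleavage): it sets out from 9, isolated after the methanolysis, and returns at 10. The benzyl ether is cleaved by acidolysis with CF3CO2H and pentamethylbenzene as cation scavenger at rt to 40 °C. This leaves the enone and the C5 methoxy group alone and makes no new intermediate.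

## Further compounds

F1 | step 6 | 1-(4-benzyloxy-6-hydroxy-2,3-dimethoxyphenyl)ethanone | CC(=O)c1c(O)cc(OCc2ccccc2)c(OC)c1OC
F2 | step 6 | 1-(4-benzyloxy-6-hydroxy-2,3-dimethoxyphenyl)-3-[3,4-dimethoxy-5-(pivaloyloxy)phenyl]propane-1,3-dione | COc1c(OC)c(OCc2ccccc2)cc(O)c1C(=O)CC(=O)c1cc(OC)c(OC)c(OC(=O)C(C)(C)C)c1
F3 | step 5 | 5-formyl-2,3-dimethoxyphenyl pivalate | COc1cc(C=O)cc(OC(=O)C(C)(C)C)c1OC
F4 | step 5 | 1-(4-benzyloxy-2,3-dimethoxyphenyl)-3-[3,4-dimethoxy-5-(pivaloyloxy)phenyl]-3-hydroxypropan-1-one (racemic) | COc1c(OC)c(OCc2ccccc2)ccc1C(=O)CC(O)c1cc(OC)c(OC)c(OC(=O)C(C)(C)C)c1
F5 | step 1 | disodium salt of the cyclic 2,3-borate of gallacetophenone | CC(=O)c1ccc([O-])c2O[B-](O)(O)Oc12.[Na+].[Na+]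
F6 | step 1 | sodium salt of the cyclic 2,3-borate of 1-(4-benzyloxy-2,3-dihydroxyphenyl)ethanone | CC(=O)c1ccc(OCc3ccccc3)c2O[B-](O)(O)Oc12.[Na+]
F0 | step 7 | none | none
A1 | alternative 1 | 1-[2-hydroxy-5,6-dimethoxy-4-(methoxymethoxy)phenyl]-3-[3,4-dimethoxy-5-(methoxymethoxy)phenyl]propane-1,3-dione | COCOc1cc(O)c(C(=O)CC(=O)c2cc(OC)c(OC)c(OCOC)c2)c(OC)c1OC
A2 | alternative 1 | 1-[6-hydroxy-2,3-dimethoxy-4-(methoxymethoxy)phenyl]ethanone | CC(=O)c1c(O)cc(OCOC)c(OC)c1OC
A3 | alternative 1 | 5-bromo-1,2-dimethoxy-3-(methoxymethoxy)benzene | COCOc1cc(Br)cc(OC)c1OC
A4 | alternative 1 | carbon monoxide | [C-]#[O+]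
A5 | alternative 2 | 5-tert-butoxy-3,4-dimethoxy-2-(2-methyl-1,3-dithian-2-yl)phenol | CC1(SCCCS1)c2c(O)cc(OC(C)(C)C)c(OC)c2OC
A6 | alternative 2 | 4-(1-tert-butoxyethenyl)-3,4-dimethoxy-2-(2-methyl-1,3-dithian-2-yl)cyclobut-2-en-1-one (racemic) | COC1=C(C2(C)SCCCS2)C(=O)C1(OC)C(=C)OC(C)(C)C
A7 | alternative 2 | dimethyl squarate (3,4-dimethoxycyclobut-3-ene-1,2-dione) | COC1=C(OC)C(=O)C1=O
A8 | alternative 3 | 5,6-dimethoxy-2-[3,4-dimethoxy-5-(triisopropylsilyloxy)phenyl]-7-(triisopropylsilyloxy)-4H-chromen-4-one | COc1cc(-c2cc(=O)c3c(OC)c(OC)c(O[Si](C(C)C)(C(C)C)C(C)C)cc3o2)cc(O[Si](C(C)C)(C(C)C)C(C)C)c1OC
A9 | alternative 3 | 2-iodo-3,4-dimethoxy-5-(triisopropylsilyloxy)phenol | COc1c(OC)c(O[Si](C(C)C)(C(C)C)C(C)C)cc(O)c1I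
A10 | alternative 3 | (5-ethynyl-2,3-dimethoxyphenoxy)triisopropylsilane | C#Cc1cc(OC)c(OC)c(O[Si](C(C)C)(C(C)C)C(C)C)c1
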